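## Structural features

The target 21 is a depsidone. Ring A (a pentasubstituted benzaldehyde) and ring B (a hexasubstituted benzene) are joined twice, by a diaryl ether oxygen and by an ester, and these two links close the seven-membered lactone ring C. Ring B is also fused to a 2,2-dimethyl-2,3-dihydropyran-4-one (ring D), so rings B and D together form a chroman-4-one.

In the labels used below, ring A carries the lactone carbonyl at a1, a methyl at a2, hydrogen at a3, a hydroxyl at a4, the formyl group at a5 and the ether oxygen at a6. Ring B is numbered as a chromanone: ketone at C4, methyl at C5, lactone oxygen at C6, ether oxygen at C7, free hydroxyl at C8, and O1 next to the gem-dimethyl carbon C2.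

There is no stereocentre and no stereogenic double bond, so no stereocentres stand next to each other. The problem is constitutional: the order of substituents on two crowded rings, and which of the neighbouring oxygens O6 and O7 becomes the ester and which the ether.

The fragile groups are the aryl ester of ring C (opened by hydroxide, alkoxide and even methanol), the o-hydroxybenzaldehyde, and the β-aryloxy ketone of ring D (retro-oxa-Michael opening). A diaryl ether next to a free phenol can also migrate to the neighbouring oxygen (Smiles rearrangement).

The real difficulty is steric. The ether joins a6 (between a1 and a5) to C7 (between C6 and C8), and the ester joins a di-ortho-substituted acid carbon to a di-ortho-substituted phenol, so copper-mediated ether synthesis and ordinary esterification are both unattractive.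

The key step exploits the fact that a1, a2, a5 and a6, with the lactone carbonyl, the methyl, a hydrogen and the ether oxygen, are C5, C6, C3 and C4 of a 4-aryloxy-6-methyl-2-pyranone-5-carboxylate. Exchanging the O1–C2 bridge of that pyranone for the two carbons of a ketene acetal supplies a3 and a4 with its oxygen.

## Logic of the disconnections

**21 to 19.** The bond cut is the C–C bond between a5 and the formyl carbon. It is cut first because the aldehyde would not tolerate the ether cleavage and the hot cycloaddition that precede it. In 19 an electrophile can attack only ring A, since ring B has no hydrogen. The gain is removal of the most reactive function from every earlier stage. The demand is regiochemical: a5, between the two oxygens, must be preferred to a3, between hydroxyl and methyl.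

**19 to 18.** The two phenolic O–H bonds are exchanged for O–CH3 bonds at a4 and C8. The a4 methyl ether is what the key step delivers, and the C8 methyl ether is carried unchanged from 5, so the masking costs no step and keeps both phenols silent during the acylating and base-sensitive stages. The forward step needs one reagent that cleaves both ethers and spares the aryl ester, the diaryl ether and the tertiary alkyl aryl ether of ring D.

**18 to 14 and 15.** The bonds cut are a2–a3 and a4–a5; in the reverse sense a CO2 bridge is restored between a2 and a5. This is the place to cut because it turns ring A, with four different substituents in fixed order, into a pyranone that comes from 1. The two crowded links of ring C then become substitutions at electrophilic pyranone carbons, made before ring A exists. The forward step must orient 15 so that its CH2 bonds to the methyl-bearing carbon, and the aryl lactone must survive the heat and the methanol released.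

**14 to 12 to 11.** The acyl–O6 bond of ring C is cut, and the acid so revealed is traced to its methyl ester. The lactone is closed from the free acid by activation and not by exchange of the methyl ester, because the aryl ester/methanol equilibrium lies on the side of the methyl ester. The gain is an open ether with a single free phenol, so the closure has no regiochemical choice. The methyl ester must be removed without hydroxide, which would open the pyranone, and the closure must run without phenoxide, which could move the pyranone from O7 to O6.

**11 to 4 and 10.** The bond cut is C4(pyranone)–O7. C4 of 4 is the β-carbon of a vinylogous acid chloride, so the crowded ether forms by addition–elimination near room temperature without copper. The gain is two fragments of similar size, each at most three steps from commercial material. The demand is that O7 and not O6 attacks; this rests on the higher acidity of the 7-hydroxyl (para to the ketone) and on a base that ionises only that hydroxyl.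

**4 to 3 to 1.** The C4–Cl bond is traced to the C4–OH of 3. Then the O1–C2 lactone bond and the C–C bond to the acetyl carbon are cut, leaving 1 and an acetyl unit. The gain is complete: all carbons of the pyranone, the future a2 methyl and the future lactone carbonyl come from one symmetrical diester. The demand is mono-C-acylation and closure onto the distal ester only; the proximal ester cannot be reached in a six-membered ring.

**10 to 9.** The O7–CH3 bond is restored. This allows both ring B methoxy groups to come from 5. The forward step must remove the 7-methyl and keep the 8-methyl; the free 6-hydroxyl next to O7 and the ketone para to O7 provide the bias.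

**9 to 6 and 7, and 6 to 5.** In ring D the aryl–acyl bond C4a–C4 and the O1–C2 bond are cut, then the hydroquinone is traced to the quinone. The gain is a commercial quinone that already holds the methyl and three of the four ring B oxygens in the right order. Only one ring carbon of 6 is unsubstituted, so the acylation has no positional choice; the demand is C-acylation rather than C-alkylation by the unsaturated acid.

## Other disconnections considered

**Alternative 1:** The cut is the C5–C6 bond of ring B, made by thermal ring expansion of a squaric acid derivative.

- Forward key step: a 1-propenyl organometallic adds to the mixed squarate A3 (made from dimethyl squarate A5 and the ring A phenol A4) to give cyclobutenone A2. Heating opens the four-membered ring, the ketene closes onto the propenyl terminus by 6π electrocyclisation, and tautomerisation gives hydroquinone A1, which already holds the ether to ring A and the methoxy group.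
- In favour: ring A comes from an available arene, so its pattern is never in question. The crowded ether is made by addition–elimination on a squarate, which is equal to the chosen plan on that point.
- Better than the chosen plan: the two ring B oxygens that become lactone and pyran oxygen are differentiated by construction, so no selective demethylation and no choice between two catechol oxygens is needed.
- Against: the organometallic must add to the carbonyl next to the methoxy-bearing carbon and spare the benzoate; the preference is one of degree. A4 is a hindered, hydrogen-bonded phenol and a poor partner for the squarate exchange. A1 is an air-sensitive hydroquinone. Ring D must then be annulated with 7 in strong acid in the presence of the ester. The lactone must still be closed at the end from a di-ortho-substituted benzoate.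
- Comparison: on structure, both plans reach 18 with ring B complete, and this one would pass through the seco ester F1 of the fallback to step 9. On mechanism, both key steps are reagent-free pericyclic processes. On step economy, about six steps lead from A4 and A5 to 18, against seven in the longest line here, which is equal or slightly better. The chosen plan is preferred by a small margin because ring C is complete before the last skeleton-building step.

**Alternative 2:** The cut is at the lactone oxygen (carbonyl–O and O–C6), tracing ring C back to the six-membered pyranone ring of xanthone A7.

- Forward key step: the peroxy acid A8 adds to the xanthone carbonyl, and the ring B carbon migrates from carbon to oxygen to give depsidone A6.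
- In favour: xanthones are easy to assemble, and the hindered aryl–carbonyl bond is formed as a ketone.
- Better than the chosen plan: the ester link arises by rearrangement, with no ester cleavage and no lactonisation of a hindered acid.
- Against: the xanthone carbonyl is doubly deactivated by the ring oxygen and shielded by two peri methyl groups, so addition of the peroxy acid should be slow. The electron-rich ring B is itself open to oxidation by A8. Ring D, the differentiation of two methoxy groups and the formyl group must all be added after the sensitive lactone exists, including a Friedel–Crafts acylation.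
- Comparison: on structure, A6 leaves ring B pentasubstituted and without ring D, whereas 18 lacks only the formyl group. On mechanism, both migratory aptitude and carbonyl reactivity are uncertain, while the cycloaddition has a diene polarised for the required orientation. On step economy the count is roughly equal, but more of the steps are run on the depsidone.

**Alternative 3:** The cut goes through ring A and removes four C–C bonds.

- Forward key step: irradiation of diazo ketone A11 gives, by Wolff rearrangement, isopropenylketene A12. This adds across the aryloxyalkyne A10; warming opens the four-membered ring and 6π closure gives phenol A9.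
- In favour: the plan is convergent and builds ring A on a finished ring B with the ether in place, which is equal to the chosen plan.
- Better than the chosen plan: the formyl carbon arrives as its acetal exactly at a5, so the a5/a3 question of the final formylation does not arise.
- Against: A9 lacks the lactone carbonyl at a1, the most hindered position of ring A, so a carboxylation in competition with a3 and a lactonisation must follow. A10 requires strongly basic ynol ether chemistry on a phenol carrying an enolisable, base-sensitive chromanone. The aryl ketone of ring D can absorb light competitively.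
- Comparison: on structure, the hardest bond is postponed and not solved. On mechanism, both are pericyclic cascades with polarity-controlled orientation, which is equal. On step economy, silyl protection, ynol ether formation, the diazo ketone, carboxylation and lactonisation make this at least three steps longer.

Key step: step 9

**Remarks on the chemistry**

- Pyranone atoms are numbered O1, C2 (carbonyl), C3, C4, C5, C6 as in 2H-pyran-2-one. The atom map to ring A is a1 = C5, a2 = C6, a5 = C3, a6 = C4.
- An atom-by-atom check of this map and of ring B against chromanone 10 confirms that 14 and 18, as drawn in the compound list, lead to the constitution of 21.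
- The target has no stereocentre. 16 and 20 contain transient stereocentres, form as racemates and lose them in the same flask.
- Assumption: the 7-hydroxyl of 10, para to the ketone, is taken to be the more acidic catechol hydroxyl by about two pKa units, as in other 6,7-dihydroxychromanones.

## Route

Step 1
Reactants: 1 dimethyl 3-oxopentanedioate
Product: 3 methyl 4-hydroxy-6-methyl-2-oxo-2H-pyran-5-carboxylate, via triacylmethane diester 2 (not isolated)
Conditions: MgCl2, pyridine, AcCl, CH2Cl2, 0 °C to rt; solvent removed; conc. H2SO4, rt; ice
Reagents that add atoms: acetyl chloride CC(=O)Cl
Why: Magnesium-chelate C-acylation of the β-keto diester stops after one acetyl group because 2 is held as its chelated enolate; in strong acid the enol oxygen of the acetyl group attacks the distal ester (enol lactonisation, 6-exo-trig) with loss of methanol, and the 4-hydroxy-2-pyranone is the only six-membered ring open to 2.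

Step 2
Reactants: 3 methyl 4-hydroxy-6-methyl-2-oxo-2H-pyran-5-carboxylate
Product: 4 methyl 4-chloro-6-methyl-2-oxo-2H-pyran-5-carboxylate
Conditions: POCl3, Et3N, toluene, 80 °C
Reagents that add atoms: phosphoryl chloride O=P(Cl)(Cl)Cl
Why: Deoxychlorination of a vinylogous carboxylic acid: the acidic 4-hydroxyl is O-phosphorylated and chloride substitutes at C4 by addition–elimination. Chloride is chosen over a sulfonate because a phenoxide can then attack only C4 and not a sulfonyl sulfur, and no formamide is present that could formylate C3.

Step 3
Reactants: 5 2,3-dimethoxy-5-methyl-1,4-benzoquinone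
Product: 6 2,3-dimethoxy-5-methylbenzene-1,4-diol
Conditions: H2 (1 atm), Pd/C, EtOAc, rt; filtered under Ar and used at once
Reagents that add atoms: none
Why: Catalytic hydrogenation reduces the quinone to the hydroquinone under neutral conditions; 6 re-oxidises in air and is therefore taken on directly.

Step 4
Reactants: 6 2,3-dimethoxy-5-methylbenzene-1,4-diol; 7 3-methylbut-2-enoic acid
Product: 9 6-hydroxy-7,8-dimethoxy-2,2,5-trimethylchroman-4-one, via ortho-acylphenol enone 8 (not isolated)
Conditions: P2O5, MeSO3H (Eaton's reagent), 70 °C
Reagents that add atoms: none
Why: Friedel–Crafts acylation (directly or by O-acylation and Fries shift) can occur only at the one unsubstituted ring carbon, and the phenol next to it then closes ring D by oxa-Michael addition to enone 8 (6-endo-trig). The P2O5 medium generates the acylium species and so favours C-acylation over the conjugate C-alkylation that in plain sulfonic acid leads to a dihydrocoumarin.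

Step 5
Reactants: 9 6-hydroxy-7,8-dimethoxy-2,2,5-trimethylchroman-4-one
Product: 10 6,7-dihydroxy-8-methoxy-2,2,5-trimethylchroman-4-one
Conditions: AlCl3, CH2Cl2, 0 °C to rt; aq. HCl
Reagents that add atoms: none
Why: Lewis-acid ether cleavage directed by the free neighbour: AlCl3 binds O6 and chelates O7, whose methyl is then removed by chloride in an SN2 step. The 7-methoxy group is also the central one of three contiguous oxygens and para to the ketone, whereas the 8-methoxy group has none of these activations.

Step 6
Reactants: 4 methyl 4-chloro-6-methyl-2-oxo-2H-pyran-5-carboxylate; 10 6,7-dihydroxy-8-methoxy-2,2,5-trimethylchroman-4-one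
Product: 11 methyl 4-[(6-hydroxy-8-methoxy-2,2,5-trimethyl-4-oxochroman-7-yl)oxy]-6-methyl-2-oxo-2H-pyran-5-carboxylate
Conditions: KHCO3 (1.2 equiv), DMF, Ar, 25–40 °C
Reagents that add atoms: none
Why: Addition–elimination at C4 of the 4-chloropyranone (vinylogous acyl substitution). KHCO3 ionises only the more acidic 7-hydroxyl, so O7 becomes the ether oxygen; the 6-hydroxyl stays protonated, which keeps it from attacking C4 and from starting a Smiles migration.

Step 7
Reactants: 11 methyl 4-[(6-hydroxy-8-methoxy-2,2,5-trimethyl-4-oxochroman-7-yl)oxy]-6-methyl-2-oxo-2H-pyran-5-carboxylate
Product: 12 4-[(6-hydroxy-8-methoxy-2,2,5-trimethyl-4-oxochroman-7-yl)oxy]-6-methyl-2-oxo-2H-pyran-5-carboxylic acid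
Conditions: LiI, EtOAc, reflux; aq. HCl
Reagents that add atoms: none
Why: Nucleophilic dealkylation of the methyl ester by iodide (SN2 at the methyl carbon, electron-poor carboxylate as leaving group) works on hindered esters and, unlike saponification, neither opens the pyranone nor ionises the phenol.

Step 8
Reactants: 12 4-[(6-hydroxy-8-methoxy-2,2,5-trimethyl-4-oxochroman-7-yl)oxy]-6-methyl-2-oxo-2H-pyran-5-carboxylic acid
Product: 14 pyranone-fused dioxepinone (ring C closed; ring A still a 6-methyl-2-pyranone), via mixed trifluoroacetic anhydride 13 (not isolated)
Conditions: (CF3CO)2O, toluene, 0 °C to 50 °C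
Reagents that add atoms: none
Why: Lactonisation through the mixed anhydride 13, a standard closure of depsidone lactones: the C6 phenol attacks the activated acyl group intramolecularly (7-exo-trig) and trifluoroacetate leaves. The medium is acidic throughout, so no phenoxide forms and the aryl ether cannot migrate.

Step 9
Reactants: 14 pyranone-fused dioxepinone; 15 1,1-dimethoxyethene
Product: 18 depsidone bis(methyl ether) lacking the formyl group, via bridged lactone cycloadduct 16 (not isolated), via dimethoxycyclohexadiene 17 (not isolated)
Conditions: 15 (6 equiv), toluene, sealed tube, 110–130 °C
Reagents that add atoms: none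
Why: This is an inverse-electron-demand Diels–Alder reaction of an electron-poor 2-pyranone-5-carboxylate with a ketene acetal, the known route from such pyranones to 4-alkoxybenzoates. The nucleophilic CH2 of 15 bonds to pyranone C6, which is β to the ring C carbonyl on C5 and δ to the C2 carbonyl, and the acetal carbon bonds to C3 in a strongly asynchronous [4+2] addition that gives the 2-oxabicyclo[2.2.2]octenone 16. Retro-Diels–Alder loss of CO2 from 16 gives diene 17, and 1,2-elimination of methanol from its acetal carbon and the neighbouring CH2 aromatises ring A. Ring A is therefore closed by cycloaddition across the diene termini, with both new C–C bonds (a2–a3 and a4–a5) made while ring C is already in place, and not by cyclisation of a chain. No stereocentre remains, because the two bridgeheads of 16 are lost with the CO2 bridge. The selectivity needed is regiochemical: the methoxy group must end at a4, para to the lactone carbonyl and meta to the ether oxygen, and the matched polarisation of diene and ketene acetal just described secures it. The excess of 15 also takes up the methanol set free, which protects the aryl lactone from methanolysis; the aryloxy donor at C4 and the methyl at C6 make the diene less reactive than an unsubstituted pyranone ester, hence the sealed-tube heating.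

Step 10
Reactants: 18 depsidone bis(methyl ether) lacking the formyl group
Product: 19 deformyl depsidone bis-phenol (hydroxyl at a4 and at C8)
Conditions: BBr3, CH2Cl2, −78 °C to 0 °C; H2O
Reagents that add atoms: none
Why: BBr3 cleaves aryl methyl ethers by bromide attack on the methyl group of the boron–ether complex, so both methoxy groups (a4 and C8) are removed. The aryl ester, the diaryl ether and the ketone are tolerated at low temperature, which is also chosen to leave the tertiary alkyl aryl ether of ring D intact.

Step 11
Reactants: 19 deformyl depsidone bis-phenol
Product: 21 target depsidone (formyl at a5), via chloro(methoxy)methyl arene 20 (not isolated)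
Conditions: Cl2CHOCH3, TiCl4, CH2Cl2, −20 °C to 0 °C; aq. HCl
Reagents that add atoms: dichloromethyl methyl ether COC(Cl)Cl; water O
Why: Rieche formylation: TiCl4 ionises the dichloromethyl ether and binds the a4 phenoxide, so the electrophile is delivered ortho to that oxygen; ring B has no hydrogen. Of the two ortho positions, a5 lies between two oxygen donors and is less shielded than a3, which is flanked by the methyl group. The α-chloro ether 20 is hydrolysed on work-up to the aldehyde, which is then held by a hydrogen bond to the a4 hydroxyl.

## Compound list

1 | dimethyl 3-oxopentanedioate | COC(=O)CC(=O)CC(=O)OC | starting material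
2 | dimethyl 2-acetyl-3-oxopentanedioate (triacylmethane diester, not isolated) | COC(=O)CC(=O)C(C(C)=O)C(=O)OC | intermediate
3 | methyl 4-hydroxy-6-methyl-2-oxo-2H-pyran-5-carboxylate | COC(=O)C1=C(C)OC(=O)C=C1O | intermediate
4 | methyl 4-chloro-6-methyl-2-oxo-2H-pyran-5-carboxylate | COC(=O)C1=C(C)OC(=O)C=C1Cl | intermediate
5 | 2,3-dimethoxy-5-methyl-1,4-benzoquinone | COC1=C(OC)C(=O)C(C)=CC1=O | starting material
6 | 2,3-dimethoxy-5-methylbenzene-1,4-diol | COc1c(O)cc(C)c(O)c1OC | intermediate
7 | 3-methylbut-2-enoic acid | CC(C)=CC(=O)O | starting material
8 | 1-(2,5-dihydroxy-3,4-dimethoxy-6-methylphenyl)-3-methylbut-2-en-1-one (not isolated) | COc1c(O)c(C(=O)C=C(C)C)c(C)c(O)c1OC | intermediate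
9 | 6-hydroxy-7,8-dimethoxy-2,2,5-trimethylchroman-4-one | COc1c(OC)c2OC(C)(C)CC(=O)c2c(C)c1O | intermediate
10 | 6,7-dihydroxy-8-methoxy-2,2,5-trimethylchroman-4-one | COc1c(O)c(O)c(C)c2C(=O)CC(C)(C)Oc12 | intermediate
11 | methyl 4-[(6-hydroxy-8-methoxy-2,2,5-trimethyl-4-oxochroman-7-yl)oxy]-6-methyl-2-oxo-2H-pyran-5-carboxylate | COC(=O)C1=C(C)OC(=O)C=C1Oc1c(O)c(C)c2C(=O)CC(C)(C)Oc2c1OC | intermediate
12 | 4-[(6-hydroxy-8-methoxy-2,2,5-trimethyl-4-oxochroman-7-yl)oxy]-6-methyl-2-oxo-2H-pyran-5-carboxylic acid | OC(=O)C1=C(C)OC(=O)C=C1Oc1c(O)c(C)c2C(=O)CC(C)(C)Oc2c1OC | intermediate
13 | mixed anhydride of 12 with trifluoroacetic acid (not isolated) | FC(F)(F)C(=O)OC(=O)C1=C(C)OC(=O)C=C1Oc1c(O)c(C)c2C(=O)CC(C)(C)Oc2c1OC | intermediate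
14 | pyranone-fused dioxepinone: 6-methyl-2-pyranone whose C5 carbonyl is esterified by O6 and whose C4 is etherified by O7 of 8-methoxy-2,2,5-trimethylchroman-4-one | CC1=C2C(=O)Oc3c(C)c4C(=O)CC(C)(C)Oc4c(OC)c3OC2=CC(=O)O1 | intermediate
15 | 1,1-dimethoxyethene | COC(=C)OC | starting material
16 | bridged lactone cycloadduct of 14 and 15, a 2-oxabicyclo[2.2.2]oct-5-en-3-one (racemic, not isolated) | CC12OC(=O)C(C(OC)(OC)C1)C1=C2C(=O)Oc2c(C)c3C(=O)CC(C)(C)Oc3c(OC)c2O1 | intermediate
17 | dimethoxycyclohexadiene formed from 16 by loss of CO2 (not isolated) | CC1=C2C(=O)Oc3c(C)c4C(=O)CC(C)(C)Oc4c(OC)c3OC2=CC(OC)(OC)C1 | intermediate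
18 | depsidone bis(methyl ether) lacking the formyl group (methoxy at a4 and at C8) | COc1cc(C)c2c(c1)Oc1c(OC)c3OC(C)(C)CC(=O)c3c(C)c1OC2=O | intermediate
19 | deformyl depsidone bis-phenol (hydroxyl at a4 and at C8) | Cc1cc(O)cc2c1C(=O)Oc1c(C)c3c(c(O)c1O2)OC(C)(C)CC3=O | intermediate
20 | a5-[chloro(methoxy)methyl] derivative of 19 (racemic, not isolated) | Cc1cc(O)c(C(Cl)OC)c2c1C(=O)Oc1c(C)c3c(c(O)c1O2)OC(C)(C)CC3=O | intermediate
21 | target depsidone CNP0271978.0 (formyl at a5) | Cc1cc(O)c(C=O)c2c1C(=O)Oc1c(C)c3c(c(O)c1O2)OC(C)(C)CC3=O | target

## Step count and least certain steps

Total: 11 steps. The longest linear sequence is 9 steps (5 to 21 through steps 3 to 11). The pyranone arm (steps 1 and 2) joins at step 6.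

**Step 9 (key step).** What may go wrong: the cycloaddition may be too slow, because the aryloxy donor at C4 and the methyl at C6 make the diene less electron-poor. Prolonged heating could then let the ketene acetal polymerise, or attack the strained aryl lactone or C4 as a nucleophile, or let methanol open ring C if scavenging falls behind.

Fallback: the same cycloaddition is run one stage earlier, on the open ester 11, which has no strained lactone. The free hydroxyl takes up one further equivalent of 15 as an orthoester, which mild aqueous acid returns to the phenol. This should give methyl 2-[(6-hydroxy-8-methoxy-2,2,5-trimethyl-4-oxochroman-7-yl)oxy]-4-methoxy-6-methylbenzoate F1. Iodide dealkylation (LiI, pyridine, reflux) would give 2-[(6-hydroxy-8-methoxy-2,2,5-trimethyl-4-oxochroman-7-yl)oxy]-4-methoxy-6-methylbenzoic acid F2, and (CF3CO)2O in toluene closes ring C. The fallback sets out from 11 and comes back to the route at 18.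

**Step 6.** What may go wrong: attack through O6 instead of O7, or base-induced migration of the pyranone from O7 to O6 through a spiro intermediate (Smiles rearrangement). Either inverts the positions of ether and ester in ring C.

Fallback: the two oxygens are differentiated by protection and not by acidity. From 9, the 6-hydroxyl is protected (MOMCl, iPr2NEt, CH2Cl2) to give 7,8-dimethoxy-6-(methoxymethoxy)-2,2,5-trimethylchroman-4-one F3. NaSEt in DMF at 90 °C then removes the 7-methyl group by SN2 (the phenoxide para to the ketone is the better leaving group) to give 7-hydroxy-8-methoxy-6-(methoxymethoxy)-2,2,5-trimethylchroman-4-one F4. F4 with K2CO3 and 4 in DMF can react only through O7 and gives methyl 4-{[8-methoxy-6-(methoxymethoxy)-2,2,5-trimethyl-4-oxochroman-7-yl]oxy}-6-methyl-2-oxo-2H-pyran-5-carboxylate F5. CF3CO2H in CH2Cl2 at 0 °C removes the acetal. The fallback sets out from 9 and comes back at 11; because it starts at 9 it also replaces step 5, should the directed demethylation be unselective.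

**Step 11.** What may go wrong: formylation at a3 instead of a5, or at both, because a3 is para to the ether oxygen and also ortho to the hydroxyl.

Fallback: a3 is blocked. If a3 is the more reactive site, bromination of 19 (NBS, MeCN, 0 °C, dark) goes there and gives the a3-bromo derivative of 19 F6. Rieche formylation of F6 can then occur only at a5 and gives the a3-bromo derivative of 21 F7. Hydrodebromination (HCO2H, Et3N, Pd(OAc)2, PPh3, DMF, 60 °C; zerovalent palladium formed in the flask) removes the bromine and spares the aldehyde. The fallback sets out from 19 and comes back at 21.

**Step 4.** What may go wrong: conjugate C-alkylation of the arene by the β-carbon of 7, followed by lactonisation, may outrun C-acylation. This would build a dihydrocoumarin ring from the same atoms instead of the chromanone.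

Fallback: ring D is built by Kabbe condensation. 6 is C-acetylated at its only free position (AcOH, BF3·OEt2, 90 °C) to give 1-(2,5-dihydroxy-3,4-dimethoxy-6-methylphenyl)ethanone F8. Acetone and pyrrolidine in toluene at reflux (enamine aldol, dehydration, oxa-Michael) then close the 2,2-dimethylchromanone. The fallback sets out from 6 and comes back at 9.

## Further compounds

F1 | step 9 | methyl 2-[(6-hydroxy-8-methoxy-2,2,5-trimethyl-4-oxochroman-7-yl)oxy]-4-methoxy-6-methylbenzoate | COC(=O)c1c(C)cc(OC)cc1Oc1c(O)c(C)c2C(=O)CC(C)(C)Oc2c1OC
F2 | step 9 | 2-[(6-hydroxy-8-methoxy-2,2,5-trimethyl-4-oxochroman-7-yl)oxy]-4-methoxy-6-methylbenzoic acid | OC(=O)c1c(C)cc(OC)cc1Oc1c(O)c(C)c2C(=O)CC(C)(C)Oc2c1OC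
F3 | step 6 | 7,8-dimethoxy-6-(methoxymethoxy)-2,2,5-trimethylchroman-4-one | COCOc1c(C)c2C(=O)CC(C)(C)Oc2c(OC)c1OC
F4 | step 6 | 7-hydroxy-8-methoxy-6-(methoxymethoxy)-2,2,5-trimethylchroman-4-one | COCOc1c(C)c2C(=O)CC(C)(C)Oc2c(OC)c1O
F5 | step 6 | methyl 4-{[8-methoxy-6-(methoxymethoxy)-2,2,5-trimethyl-4-oxochroman-7-yl]oxy}-6-methyl-2-oxo-2H-pyran-5-carboxylate | COCOc1c(C)c2C(=O)CC(C)(C)Oc2c(OC)c1OC1=CC(=O)OC(C)=C1C(=O)OC
F6 | step 11 | a3-bromo derivative of 19 | Cc1c(Br)c(O)cc2c1C(=O)Oc1c(C)c3c(c(O)c1O2)OC(C)(C)CC3=O
F7 | step 11 | a3-bromo derivative of 21 | Cc1c(Br)c(O)c(C=O)c2c1C(=O)Oc1c(C)c3c(c(O)c1O2)OC(C)(C)CC3=O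
F8 | step 4 | 1-(2,5-dihydroxy-3,4-dimethoxy-6-methylphenyl)ethanone | COc1c(O)c(C(C)=O)c(C)c(O)c1OC
A1 | alternative 1 | methyl 2-(2,5-dihydroxy-6-methoxy-3-methylphenoxy)-4-methoxy-6-methylbenzoate | COC(=O)c1c(C)cc(OC)cc1Oc1c(O)c(C)cc(O)c1OC
A2 | alternative 1 | methyl 2-{[3-hydroxy-2-methoxy-4-oxo-3-[(E)-prop-1-enyl]cyclobut-1-en-1-yl]oxy}-4-methoxy-6-methylbenzoate (racemic) | COC(=O)c1c(C)cc(OC)cc1OC1=C(OC)C(O)(/C=C/C)C1=O
A3 | alternative 1 | methyl 4-methoxy-2-[(2-methoxy-3,4-dioxocyclobut-1-en-1-yl)oxy]-6-methylbenzoate | COC(=O)c1c(C)cc(OC)cc1OC1=C(OC)C(=O)C1=O
A4 | alternative 1 | methyl 2-hydroxy-4-methoxy-6-methylbenzoate | COC(=O)c1c(C)cc(OC)cc1O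
A5 | alternative 1 | dimethyl squarate (3,4-dimethoxycyclobut-3-ene-1,2-dione) | COC1=C(OC)C(=O)C1=O
A6 | alternative 2 | depsidone core with ring A acetate and ring B dimethyl ether | Cc1cc(OC(C)=O)cc2c1C(=O)Oc1c(C)cc(OC)c(OC)c1O2
A7 | alternative 2 | 6-acetoxy-3,4-dimethoxy-1,8-dimethylxanthen-9-one | Cc1cc(OC(C)=O)cc2c1C(=O)c1c(C)cc(OC)c(OC)c1O2
A8 | alternative 2 | trifluoroperacetic acid | OOC(=O)C(F)(F)F
A9 | alternative 3 | diaryl ether with ring A complete except for the lactone carbonyl (a5 dimethyl acetal, O6 silyl ether) | Cc1cc(O)c(C(OC)OC)c(Oc2c(OC)c3OC(C)(C)CC(=O)c3c(C)c2O[Si](C)(C)C(C)(C)C)c1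
A10 | alternative 3 | 6-(tert-butyldimethylsilyloxy)-7-(3,3-dimethoxyprop-1-ynyloxy)-8-methoxy-2,2,5-trimethylchroman-4-one | COC(OC)C#COc1c(OC)c2OC(C)(C)CC(=O)c2c(C)c1O[Si](C)(C)C(C)(C)C
A11 | alternative 3 | 1-diazo-3-methylbut-3-en-2-one | CC(=C)C(=O)C=[N+]=[N-]
A12 | alternative 3 | isopropenylketene (3-methylbuta-1,3-dien-1-one) | CC(=C)C=C=O
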